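Readings and results were computed for substances that don't exist.

**Reagent budget.** Counting reagent is the easy step, if each substrate converted takes one reagent and each over-reacted product takes a second. For alpha 165% is the reagent budget, reagent charged over substrate charged at the given volume ratio, where the budget is [reagent in the second phase] times that ratio over [substrate]; gamma has 110%. So over-reacted product equals the budget's excess over the substrate charge, 65.0% in alpha, plus substrate left, minus reagent unspent, and those last two terms are a correction.

all flasks: substrate 2.0 × 10⁻⁴ M

| charge | reagent in the second phase | remark | time | volume of the second phase over the first |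
|---|---|---|---|---|
| green | 0.23 mM | run made earlier |  |  |
| teal | 0.25 mM | run made earlier |  |  |
| ochre | 0.26 mM | run made earlier |  |  |
| gamma | 0.220 mM |  | 4.0 min | 1.0 |
| alpha | 0.330 mM |  | 4.0 min | 1.0 |

| run | time / min | target / % | isomer of the product / % | substrate / % | over-reacted product / % |
|---|---|---|---|---|---|
| green | 0.250 | 19.5 | 1.2 | 77.6 | 1.5 |
| green | 0.500 | 32.2 | 3.2 | 59.4 | 4.7 |
| green | 1.33 | 42.1 | 6.7 | 34.8 | 15.4 |
| green | 3.00 | 43.4 | 8.4 | 22.1 | 25.5 |
| teal | 0.250 | 21.2 | 0.6 | 76.1 | 0.9 |
| teal | 0.500 | 33.9 | 3.3 | 57.3 | 6.1 |
| teal | 1.33 | 43.4 | 7.1 | 31.7 | 17.5 |
| teal | 3.00 | 43.8 | 8.5 | 18.3 | 29.4 |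
| ochre | 0.667 | 38.5 | 4.4 | 47.7 | 9.1 |
| ochre | 1.33 | 43.6 | 7.2 | 30.1 | 18.8 |
| ochre | 2.00 | 44.0 | 8.4 | 22.5 | 25.8 |
| ochre | 3.00 | 42.8 | 7.9 | 16.8 | 31.7 |

(each reading ± 0.3 percentage points)

- in the second phase: reagent in the second phase; everything else is in the first
- charges count per volume of the first phase; a concentration in a rate is the amount of a species over the volume of its own phase; every rate counts per litre of the first phase
- the earlier runs hold the two phases in the same ratio of volumes as the flask asked about

- which of these there is most of at the end, counted by the substrate in it, gamma (isomer of the product / over-reacted product / substrate / target)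
- which of these there is most of at the end, counted by the substrate in it, alpha (isomer of the product / over-reacted product / substrate / target)
- the largest of these amounts at the end, in percent of the substrate charged, gamma
- the largest of these amounts at the end, in percent of the substrate charged, alpha

**Lower bound.** Ochre, with a budget of 130%, reads as 15.1% unspent at 3.00 min, a share of 11.6%. If alpha keeps that share and has no substrate left, its over-reacted product is 45.8%, more than the highest target reading, 44.0%.

**Upper bound.** From 2.00 min to 3.00 min ochre's readings put unspent reagent at 0.566 of its earlier value and substrate at 0.747. One more such step gives alpha 66.7%.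

**Gamma's ceiling.** Taking substrate as green's last reading of 22.1% and no reagent unspent, the balance puts gamma's over-reacted product at 32.1%, less than green's target reading of 43.4%.

**The check.** The forecast, noting that “this is an extrapolation beyond the tested reagent range”, gave target at 43.8% for gamma and over-reacted product at 52% for alpha, the latter inside the bracket. The flasks give target at 43.9% in gamma and over-reacted product at 52.1% in alpha.

    reagent in the reaction phase ⇌ reagent in the second phase, rate k1*([reagent in the reaction phase] - [reagent in the second phase]/K1) per volume of the first phase (partition coefficient = 0.420, kL = 0.0790 s⁻¹)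
    substrate + reagent in the reaction phase → target (k = 160 M⁻¹ s⁻¹)
    reagent in the reaction phase + target → over-reacted product (k = 82.0 M⁻¹ s⁻¹)
    target ⇌ isomer of the product (K = 0.190, k = 0.00930 s⁻¹)

**Alpha's reagent.** Alpha's budget leaves 19.2% unspent at 4.00 min. In alpha, reagent in the reaction phase is made 4.48 times faster than it is used at 0.0713 min, each step taken net, but the ratio is 0.304 at 4.00 min. At that time in alpha the substrate step uses it at 0.35 of the over-reaction's rate.

**Second flask.** A neighbour flask, alpha with 5.0 × 10⁻⁴ M of substrate, has a budget of 66.0%, below its substrate charge: reagent is the limiting reagent there, and substrate converted plus over-reacted product can total that much. At 4.00 min that neighbour flask leaves 44.4% substrate and holds 10.4% over-reacted product, so substrate converted plus over-reacted product total 66.0%.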